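**Retrosynthetic overview** (locants are those of the hexahydro-1H-indene core of the target: C1 CHMe, C2 C=O, C3 CHEt, C3a, C4 C(Et)CO2H, C5 C(Et)(dienyl), C6=C7(Me), C7a)
1. Target 32 ⇐ bicyclic aldehyde 29 by oxidation-level changes only (C4–CHO → CO2H; C2–OTBS → C2=O).
2. 29 ⇐ acyclic pentaenal 28 by cutting C3a–C7a and C4–C5 (intramolecular [4+2]). The enabling feature is the cyclohexene ring C3a–C4–C5–C6=C7–C7a, whose only double bond lies between the two bonds to be made, together with the C1–C2–C3 bridge that ties diene terminus C7a to dienophile carbon C3a. Both rings therefore form in one operation; 28 is generated in the flask from aldehyde 27 by Wittig olefination.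
3. 27 ⇐ alkyne 13 + trienyl iodide 22 (hydrozirconation/Negishi coupling at the future C6–C7 bond).
4. 13 ⇐ aldehyde 7 (C3 centre by auxiliary-controlled hydroxymethylation) + propargylic mesylate 10 (C1 centre by Marshall propargylation).
5. 22 ⇐ (E)-β-bromostyrene + ethyl pent-2-ynoate (syn-cupration), then ethylcupration of a terminal enyne.

Key step: step 18

Remark: in step 8 the chirality transfer is assumed to run by anti-SN2′ palladation, Pd-to-Zn exchange with retention and a cyclic SE2′ addition, so that the (R)-mesylate gives the (S)-methyl centre; the neighbouring carbinol centre is oxidised in step 21, so either epimer there would serve.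

**Step 1**
Reactants: 1 (R)-4-benzyl-1,3-oxazolidin-2-one
Product: 2 (R)-4-benzyl-3-butanoyl-1,3-oxazolidin-2-one
Conditions: n-BuLi, THF, −78 °C; butanoyl chloride, −78 → 0 °C
Reagents that add atoms: butanoyl chloride, CCCC(=O)Cl
Why: N-acylation of the lithiated oxazolidinone by the acid chloride; no stereocentre is touched.

**Step 2**
Reactants: 2 (R)-4-benzyl-3-butanoyl-1,3-oxazolidin-2-one
Product: 4 (R)-4-benzyl-3-[(2S)-2-(hydroxymethyl)butanoyl]-1,3-oxazolidin-2-one, via titanium (Z)-enolate 3 (not isolated)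
Conditions: TiCl4, i-Pr2NEt, CH2Cl2, 0 °C; s-trioxane, TiCl4, 0 °C
Reagents that add atoms: s-trioxane, C1OCOCO1
Why: Evans titanium-enolate hydroxymethylation; the chelated (Z)-enolate is attacked by activated formaldehyde on the face opposite the benzyl group, which sets the ethyl-bearing centre (future C3) as (S).

**Step 3**
Reactants: 4 (R)-4-benzyl-3-[(2S)-2-(hydroxymethyl)butanoyl]-1,3-oxazolidin-2-one
Product: 5 (R)-4-benzyl-3-[(2S)-2-{[(triethylsilyl)oxy]methyl}butanoyl]-1,3-oxazolidin-2-one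
Conditions: Et3SiCl, imidazole, CH2Cl2, 0 °C
Reagents that add atoms: chlorotriethylsilane, CC[Si](Cl)(CC)CC
Why: silylation of the primary alcohol differentiates the two CH2O arms before the auxiliary is removed.

**Step 4**
Reactants: 5 (R)-4-benzyl-3-[(2S)-2-{[(triethylsilyl)oxy]methyl}butanoyl]-1,3-oxazolidin-2-one
Product: 6 (2R)-2-{[(triethylsilyl)oxy]methyl}butan-1-ol
Conditions: LiBH4, MeOH (1 equiv), Et2O, 0 °C
Reagents that add atoms: none
Why: reductive cleavage of the imide at the exocyclic carbonyl releases the auxiliary 1 for re-use and leaves the stereocentre untouched (the descriptor changes only by priority).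

**Step 5**
Reactants: 6 (2R)-2-{[(triethylsilyl)oxy]methyl}butan-1-ol
Product: 7 (2S)-2-{[(triethylsilyl)oxy]methyl}butanal
Conditions: Dess–Martin periodinane, NaHCO3, CH2Cl2, 0 °C → rt
Reagents that add atoms: none
Why: buffered Dess–Martin oxidation should give the α-branched aldehyde without epimerisation; it is used crude.

**Step 6**
Reactants: 8 pent-3-yn-2-one
Product: 9 (2R)-pent-3-yn-2-ol
Conditions: RuCl[(R,R)-TsDPEN](p-cymene) (cat.), i-PrOH, rt
Reagents that add atoms: none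
Why: Noyori asymmetric transfer hydrogenation of an ynone; the (R,R)-catalyst should deliver the (R)-propargylic alcohol.

**Step 7**
Reactants: 9 (2R)-pent-3-yn-2-ol
Product: 10 (2R)-pent-3-yn-2-yl methanesulfonate
Conditions: MsCl, Et3N, CH2Cl2, −78 → 0 °C
Reagents that add atoms: methanesulfonyl chloride, CS(=O)(=O)Cl
Why: O-sulfonylation proceeds with retention because the C–O bond is not broken.

**Step 8**
Reactants: 7 (2S)-2-{[(triethylsilyl)oxy]methyl}butanal; 10 (2R)-pent-3-yn-2-yl methanesulfonate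
Product: 12 (2S,3S,4S)-2-ethyl-4-methyl-1-[(triethylsilyl)oxy]hept-5-yn-3-ol, via allenylzinc reagent 11 (not isolated)
Conditions: Pd(OAc)2 (cat.), PPh3 (cat.), Et2Zn, THF, −78 → −20 °C
Reagents that add atoms: none
Why: Marshall propargylation; the chiral allenylzinc adds through a cyclic SE2′ transition state, so the mesylate configuration sets the methyl centre (future C1) as (S) with an anti C–OH, and the methyl alkyne needed later is delivered at the same time.

**Step 9**
Reactants: 12 (2S,3S,4S)-2-ethyl-4-methyl-1-[(triethylsilyl)oxy]hept-5-yn-3-ol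
Product: 13 (2S,3S,4S)-3-[(tert-butyldimethylsilyl)oxy]-2-ethyl-4-methyl-1-[(triethylsilyl)oxy]hept-5-yne
Conditions: TBSOTf, 2,6-lutidine, CH2Cl2, −78 → 0 °C
Reagents that add atoms: tert-butyldimethylsilyl triflate, CC(C)(C)[Si](C)(C)OS(=O)(=O)C(F)(F)F
Why: the silyl triflate protects the hindered secondary alcohol as an ether that outlasts the primary triethylsilyl ether.

**Step 10**
Reactants: 14 (E)-(2-bromoethenyl)benzene; 15 ethyl pent-2-ynoate
Product: 17 ethyl (2E,4E)-3-ethyl-5-phenylpenta-2,4-dienoate, via lithium distyrylcuprate 16 (not isolated)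
Conditions: 14, t-BuLi, Et2O, −78 °C; CuI, −40 °C; 15, THF, −78 °C; MeOH, −78 °C
Reagents that add atoms: none
Why: syn-carbocupration of the 2-ynoate by the alkenylcuprate with cold protonation places the styryl group trans to the ester and keeps the styryl (E)-geometry.

**Step 11**
Reactants: 17 ethyl (2E,4E)-3-ethyl-5-phenylpenta-2,4-dienoate
Product: 18 (2E,4E)-3-ethyl-5-phenylpenta-2,4-dien-1-ol
Conditions: DIBAL-H, CH2Cl2, −78 °C
Reagents that add atoms: none
Why: 1,2-reduction of the conjugated ester to the allylic alcohol without touching the diene.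

**Step 12**
Reactants: 18 (2E,4E)-3-ethyl-5-phenylpenta-2,4-dien-1-ol
Product: 19 (2E,4E)-3-ethyl-5-phenylpenta-2,4-dienal
Conditions: MnO2, CH2Cl2, rt
Reagents that add atoms: none
Why: chemoselective allylic oxidation under neutral conditions keeps the alkene geometry.

**Step 13**
Reactants: 19 (2E,4E)-3-ethyl-5-phenylpenta-2,4-dienal
Product: 20 [(1E,3E)-3-ethylhexa-1,3-dien-5-yn-1-yl]benzene
Conditions: TMSCHN2, LDA, THF, −78 °C → rt
Reagents that add atoms: (trimethylsilyl)diazomethane, C[Si](C)(C)C=[N+]=[N-]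
Why: Colvin homologation (1,2-addition, Peterson elimination, 1,2-hydride shift of the alkylidene carbene) turns the enal into the terminal enyne without conjugate addition.

**Step 14**
Reactants: 20 [(1E,3E)-3-ethylhexa-1,3-dien-5-yn-1-yl]benzene
Product: 22 [(1E,3E,5E)-3,5-diethyl-6-iodohexa-1,3,5-trien-1-yl]benzene, via trienylcopper 21 (not isolated)
Conditions: EtMgBr, CuBr·SMe2, THF, −60 → −30 °C; I2, −60 → 0 °C
Reagents that add atoms: ethylmagnesium bromide, CC[Mg]Br; iodine, II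
Why: Normant carbocupration adds ethyl and copper syn across the terminal alkyne (ethyl to the internal carbon), and iodinolysis with retention puts iodine trans to the dienyl chain.

**Step 15**
Reactants: 13 (2S,3S,4S)-3-[(tert-butyldimethylsilyl)oxy]-2-ethyl-4-methyl-1-[(triethylsilyl)oxy]hept-5-yne; 22 [(1E,3E,5E)-3,5-diethyl-6-iodohexa-1,3,5-trien-1-yl]benzene
Product: 25 (2S,3S,4S,5E,7E,9E,11E)-3-[(tert-butyldimethylsilyl)oxy]-2,8,10-triethyl-4,6-dimethyl-12-phenyl-1-[(triethylsilyl)oxy]dodeca-5,7,9,11-tetraene, via alkenylzirconocene chloride 23 (not isolated), via alkenylzinc chloride 24 (not isolated)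
Conditions: Cp2Zr(H)Cl, THF, 50 °C; ZnCl2, 0 °C; 22, Pd(PPh3)4 (cat.), rt
Reagents that add atoms: none
Why: Schwartz hydrozirconation is syn and, after equilibration, places Zr on the less hindered methyl-bearing carbon; Zr-to-Zn exchange and Negishi coupling proceed with retention in both partners and should give the all-(E) tetraene.

**Step 16**
Reactants: 25 the bis-silylated tetraene
Product: 26 (2S,3S,4S,5E,7E,9E,11E)-3-[(tert-butyldimethylsilyl)oxy]-2,8,10-triethyl-4,6-dimethyl-12-phenyldodeca-5,7,9,11-tetraen-1-ol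
Conditions: HF·pyridine, pyridine, THF, 0 °C
Reagents that add atoms: none
Why: buffered fluoride cleaves the primary triethylsilyl ether selectively; the hindered secondary TBS ether and the polyene should survive.

**Step 17**
Reactants: 26 the tetraenol
Product: 27 (2R,3S,4S,5E,7E,9E,11E)-3-[(tert-butyldimethylsilyl)oxy]-2,8,10-triethyl-4,6-dimethyl-12-phenyldodeca-5,7,9,11-tetraenal
Conditions: Dess–Martin periodinane, NaHCO3, CH2Cl2, 0 °C
Reagents that add atoms: none
Why: buffered Dess–Martin oxidation gives the α-branched aldehyde without epimerisation (the descriptor changes only by priority); it is used at once.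

**Step 18**
Reactants: 27 the tetraenal
Product: 29 (1S,2S,3S,3aR,4R,5R,7aR)-2-[(tert-butyldimethylsilyl)oxy]-3,4,5-triethyl-5-[(1E,3E)-2-ethyl-4-phenylbuta-1,3-dien-1-yl]-1,7-dimethyl-2,3,3a,4,5,7a-hexahydro-1H-indene-4-carbaldehyde, via pentaenal 28 (not isolated)
Conditions: 2-(triphenylphosphoranylidene)butanal, BHT (cat.), toluene (high dilution), 100 °C, dark
Reagents that add atoms: 2-(triphenylphosphoranylidene)butanal, CCC(C=O)=P(c1ccccc1)(c1ccccc1)c1ccccc1
Why: The stabilised formyl ylide converts 27 into the (E)-2-ethyl enal 28 (Wittig reaction), whose enal and all-(E) diene then combine in a thermal intramolecular Diels–Alder reaction, the closest known type being tandem Wittig/[4+2] closures of 1,6,8-nonatrienals to trans-hydrindenes. The cyclohexene closes by a concerted suprafacial [4+2] that makes C4–C5 and C3a–C7a together, and the cyclopentane closes in the same event because the three-atom C1–C2–C3 tether joins diene terminus C7a to dienophile carbon C3a. C7a is set by the C1 methyl stereocentre (A1,3 strain with the C7 methyl holds H-1 in the diene plane, so the tethered dienophile adds to one face and Me-1 ends cis to H-7a), C3a is set in the same way by the C3 ethyl stereocentre against the α-ethyl group of the enal, C5 follows from the (E)-geometry of the terminal diene bond (ethyl inside, styryldienyl outside) and C4 from the (E)-enal with the formyl group endo. The step needs the trans ring fusion and a single π-face: the anti relation of the two allylic stereocentres lets only the CHO-endo, trans-fused transition state keep both allylic hydrogens eclipsed, whereas the cis-fused and opposite-face alternatives force a methyl or ethyl group into the plane. High dilution, BHT and exclusion of light suppress bimolecular cycloaddition and polyene isomerisation, and the neopentylic aldehyde of 29 should not react further with the ylide.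

**Step 19**
Reactants: 29 the bicyclic aldehyde
Product: 30 (1S,2S,3S,3aR,4R,5R,7aR)-2-[(tert-butyldimethylsilyl)oxy]-3,4,5-triethyl-5-[(1E,3E)-2-ethyl-4-phenylbuta-1,3-dien-1-yl]-1,7-dimethyl-2,3,3a,4,5,7a-hexahydro-1H-indene-4-carboxylic acid
Conditions: NaClO2, NaH2PO4, 2-methyl-2-butene, t-BuOH/H2O, rt
Reagents that add atoms: sodium chlorite, [Na+].[O-]Cl=O
Why: Pinnick oxidation works on hindered, non-enolisable aldehydes, and the alkene scavenger traps HOCl so the styryl diene is spared.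

**Step 20**
Reactants: 30 the silyl ether acid
Product: 31 (1S,2S,3S,3aR,4R,5R,7aR)-3,4,5-triethyl-5-[(1E,3E)-2-ethyl-4-phenylbuta-1,3-dien-1-yl]-2-hydroxy-1,7-dimethyl-2,3,3a,4,5,7a-hexahydro-1H-indene-4-carboxylic acid
Conditions: HF·pyridine, THF, rt → 40 °C
Reagents that add atoms: none
Why: fluoride-driven cleavage of the hindered secondary TBS ether; the hydroxyl and the carboxyl group lie on opposite faces, so no lactone is expected.

**Step 21**
Reactants: 31 the hydroxy acid
Product: 32 (1S,3S,3aR,4R,5R,7aR)-3,4,5-triethyl-5-[(1E,3E)-2-ethyl-4-phenylbuta-1,3-dien-1-yl]-1,7-dimethyl-2-oxo-2,3,3a,4,5,7a-hexahydro-1H-indene-4-carboxylic acid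
Conditions: Dess–Martin periodinane, CH2Cl2, rt
Reagents that add atoms: none
Why: Dess–Martin oxidation of the secondary alcohol tolerates the free acid, and both α-centres (C1, C3) already carry their substituents anti to the neighbouring ring carbon, the stable arrangement, so epimerisation is not expected.

**Compound list**
1 | (R)-4-benzyl-1,3-oxazolidin-2-one | O=C1N[C@H](Cc2ccccc2)CO1 | starting material
2 | (R)-4-benzyl-3-butanoyl-1,3-oxazolidin-2-one | CCCC(=O)N1[C@H](Cc2ccccc2)COC1=O | intermediate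
3 | trichlorotitanium (Z)-enolate of 2 (formed in the flask) | CC/C=C(\O[Ti](Cl)(Cl)Cl)N1[C@H](Cc2ccccc2)COC1=O | intermediate
4 | (R)-4-benzyl-3-[(2S)-2-(hydroxymethyl)butanoyl]-1,3-oxazolidin-2-one | CC[C@@H](CO)C(=O)N1[C@H](Cc2ccccc2)COC1=O | intermediate
5 | (R)-4-benzyl-3-[(2S)-2-{[(triethylsilyl)oxy]methyl}butanoyl]-1,3-oxazolidin-2-one | CC[C@@H](CO[Si](CC)(CC)CC)C(=O)N1[C@H](Cc2ccccc2)COC1=O | intermediate
6 | (2R)-2-{[(triethylsilyl)oxy]methyl}butan-1-ol | CC[C@@H](CO[Si](CC)(CC)CC)CO | intermediate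
7 | (2S)-2-{[(triethylsilyl)oxy]methyl}butanal | CC[C@@H](CO[Si](CC)(CC)CC)C=O | intermediate
8 | pent-3-yn-2-one | CC#CC(C)=O | starting material
9 | (2R)-pent-3-yn-2-ol | C[C@@H](O)C#CC | intermediate
10 | (2R)-pent-3-yn-2-yl methanesulfonate | C[C@@H](OS(C)(=O)=O)C#CC | intermediate
11 | ethyl[(P)-penta-2,3-dien-2-yl]zinc (formed in the flask) | CC[Zn]C(C)=[C@@]=C([H])C | intermediate
12 | (2S,3S,4S)-2-ethyl-4-methyl-1-[(triethylsilyl)oxy]hept-5-yn-3-ol | CC[Si](CC)(CC)OC[C@H](CC)[C@@H](O)[C@@H](C)C#CC | intermediate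
13 | (2S,3S,4S)-3-[(tert-butyldimethylsilyl)oxy]-2-ethyl-4-methyl-1-[(triethylsilyl)oxy]hept-5-yne | CC[Si](CC)(CC)OC[C@H](CC)[C@@H](O[Si](C)(C)C(C)(C)C)[C@@H](C)C#CC | intermediate
14 | (E)-(2-bromoethenyl)benzene | Br/C=C/c1ccccc1 | starting material
15 | ethyl pent-2-ynoate | CCC#CC(=O)OCC | starting material
16 | lithium bis[(E)-2-phenylethenyl]cuprate (formed in the flask) | [Li+].c1ccccc1/C=C/[Cu-]/C=C/c1ccccc1 | intermediate
17 | ethyl (2E,4E)-3-ethyl-5-phenylpenta-2,4-dienoate | CCOC(=O)/C=C(CC)/C=C/c1ccccc1 | intermediate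
18 | (2E,4E)-3-ethyl-5-phenylpenta-2,4-dien-1-ol | OC/C=C(CC)/C=C/c1ccccc1 | intermediate
19 | (2E,4E)-3-ethyl-5-phenylpenta-2,4-dienal | O=C/C=C(CC)/C=C/c1ccccc1 | intermediate
20 | [(1E,3E)-3-ethylhexa-1,3-dien-5-yn-1-yl]benzene | C#C/C=C(CC)/C=C/c1ccccc1 | intermediate
21 | [(1E,3E,5E)-2,4-diethyl-6-phenylhexa-1,3,5-trien-1-yl]copper (formed in the flask) | [Cu]/C=C(CC)/C=C(CC)/C=C/c1ccccc1 | intermediate
22 | [(1E,3E,5E)-3,5-diethyl-6-iodohexa-1,3,5-trien-1-yl]benzene | I/C=C(CC)/C=C(CC)/C=C/c1ccccc1 | intermediate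
23 | chlorobis(cyclopentadienyl)[(2E,4S,5S,6S)-5-[(tert-butyldimethylsilyl)oxy]-6-ethyl-4-methyl-7-[(triethylsilyl)oxy]hept-2-en-2-yl]zirconium (formed in the flask; Cp drawn σ-bonded) | CC[Si](CC)(CC)OC[C@H](CC)[C@@H](O[Si](C)(C)C(C)(C)C)[C@@H](C)/C=C(C)/[Zr](Cl)(C1C=CC=C1)C1C=CC=C1 | intermediate
24 | chloro[(2E,4S,5S,6S)-5-[(tert-butyldimethylsilyl)oxy]-6-ethyl-4-methyl-7-[(triethylsilyl)oxy]hept-2-en-2-yl]zinc (formed in the flask) | CC[Si](CC)(CC)OC[C@H](CC)[C@@H](O[Si](C)(C)C(C)(C)C)[C@@H](C)/C=C(C)/[Zn]Cl | intermediate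
25 | (2S,3S,4S,5E,7E,9E,11E)-3-[(tert-butyldimethylsilyl)oxy]-2,8,10-triethyl-4,6-dimethyl-12-phenyl-1-[(triethylsilyl)oxy]dodeca-5,7,9,11-tetraene | CC[Si](CC)(CC)OC[C@H](CC)[C@@H](O[Si](C)(C)C(C)(C)C)[C@@H](C)/C=C(C)/C=C(CC)/C=C(CC)/C=C/c1ccccc1 | intermediate
26 | (2S,3S,4S,5E,7E,9E,11E)-3-[(tert-butyldimethylsilyl)oxy]-2,8,10-triethyl-4,6-dimethyl-12-phenyldodeca-5,7,9,11-tetraen-1-ol | OC[C@H](CC)[C@@H](O[Si](C)(C)C(C)(C)C)[C@@H](C)/C=C(C)/C=C(CC)/C=C(CC)/C=C/c1ccccc1 | intermediate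
27 | (2R,3S,4S,5E,7E,9E,11E)-3-[(tert-butyldimethylsilyl)oxy]-2,8,10-triethyl-4,6-dimethyl-12-phenyldodeca-5,7,9,11-tetraenal | O=C[C@H](CC)[C@@H](O[Si](C)(C)C(C)(C)C)[C@@H](C)/C=C(C)/C=C(CC)/C=C(CC)/C=C/c1ccccc1 | intermediate
28 | (2E,4S,5S,6S,7E,9E,11E,13E)-5-[(tert-butyldimethylsilyl)oxy]-2,4,10,12-tetraethyl-6,8-dimethyl-14-phenyltetradeca-2,7,9,11,13-pentaenal (formed in the flask) | O=C/C(CC)=C/[C@H](CC)[C@@H](O[Si](C)(C)C(C)(C)C)[C@@H](C)/C=C(C)/C=C(CC)/C=C(CC)/C=C/c1ccccc1 | intermediate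
29 | (1S,2S,3S,3aR,4R,5R,7aR)-2-[(tert-butyldimethylsilyl)oxy]-3,4,5-triethyl-5-[(1E,3E)-2-ethyl-4-phenylbuta-1,3-dien-1-yl]-1,7-dimethyl-2,3,3a,4,5,7a-hexahydro-1H-indene-4-carbaldehyde | CCC(/C=C/c1ccccc1)=C\[C@@]1(CC)C=C(C)[C@@H]2[C@H]([C@H](CC)[C@@H](O[Si](C)(C)C(C)(C)C)[C@H]2C)[C@@]1(CC)C=O | intermediate
30 | (1S,2S,3S,3aR,4R,5R,7aR)-2-[(tert-butyldimethylsilyl)oxy]-3,4,5-triethyl-5-[(1E,3E)-2-ethyl-4-phenylbuta-1,3-dien-1-yl]-1,7-dimethyl-2,3,3a,4,5,7a-hexahydro-1H-indene-4-carboxylic acid | CCC(/C=C/c1ccccc1)=C\[C@@]1(CC)C=C(C)[C@@H]2[C@H]([C@H](CC)[C@@H](O[Si](C)(C)C(C)(C)C)[C@H]2C)[C@@]1(CC)C(=O)O | intermediate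
31 | (1S,2S,3S,3aR,4R,5R,7aR)-3,4,5-triethyl-5-[(1E,3E)-2-ethyl-4-phenylbuta-1,3-dien-1-yl]-2-hydroxy-1,7-dimethyl-2,3,3a,4,5,7a-hexahydro-1H-indene-4-carboxylic acid | CCC(/C=C/c1ccccc1)=C\[C@@]1(CC)C=C(C)[C@@H]2[C@H]([C@H](CC)[C@@H](O)[C@H]2C)[C@@]1(CC)C(=O)O | intermediate
32 | (1S,3S,3aR,4R,5R,7aR)-3,4,5-triethyl-5-[(1E,3E)-2-ethyl-4-phenylbuta-1,3-dien-1-yl]-1,7-dimethyl-2-oxo-2,3,3a,4,5,7a-hexahydro-1H-indene-4-carboxylic acid | CCC(/C=C/c1ccccc1)=C\[C@@]1(CC)C=C(C)[C@@H]2[C@H]([C@H](CC)C(=O)[C@H]2C)[C@@]1(CC)C(=O)O | target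

**Step count:** 21 steps in total; longest linear sequence 14 steps (steps 1–5, 8, 9, 15–21).

**Steps most likely to fail**

Step 18. The olefination of the hindered α-branched aldehyde may be slow at the temperature at which the cycloaddition already runs. That would allow epimerisation α to the aldehyde, over-homologation of the enal and erosion of endo/exo or facial control. The fallback separates the two events and runs the cycloaddition under Lewis-acid control. Setting out from 27, olefination with ethyl 2-(triphenylphosphoranylidene)butanoate (CH2Cl2, 40 °C) should give ethyl (2E,4S,5S,6S,7E,9E,11E,13E)-5-[(tert-butyldimethylsilyl)oxy]-2,4,10,12-tetraethyl-6,8-dimethyl-14-phenyltetradeca-2,7,9,11,13-pentaenoate F1. DIBAL-H at −78 °C should then give the allylic alcohol (2E,4S,5S,6S,7E,9E,11E,13E)-5-[(tert-butyldimethylsilyl)oxy]-2,4,10,12-tetraethyl-6,8-dimethyl-14-phenyltetradeca-2,7,9,11,13-pentaen-1-ol F2. MnO2 at room temperature delivers enal 28, which is treated directly with Me2AlCl (CH2Cl2, −78 → −20 °C) so that the endo, trans-fused closure takes place cold; the route is rejoined at 29.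

Step 14. The organocopper reagent may metalate the acidic C–H of the conjugated alkyne instead of adding, or may add with the wrong regiochemistry. The fallback reverses the polarity of the fragment union. From 20, copper-catalysed borylative ethylation (B2pin2, EtI, CuCl/Xantphos, NaOt-Bu, THF) should give 2-[(1E,3E,5E)-2,4-diethyl-6-phenylhexa-1,3,5-trien-1-yl]-4,4,5,5-tetramethyl-1,3,2-dioxaborolane F3. In parallel, 13 is converted by Cp2Zr(H)Cl and then I2 into (2S,3S,4S,5E)-3-[(tert-butyldimethylsilyl)oxy]-2-ethyl-6-iodo-4-methyl-1-[(triethylsilyl)oxy]hept-5-ene F4. Suzuki–Miyaura coupling of F3 with F4 (Pd(dppf)Cl2, aq. K3PO4, THF) rejoins the route at 25.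

Step 8. The allenylmetal may lose configurational integrity before addition, so that chirality transfer to the methyl centre is incomplete, or the reagent may be mismatched with the α-stereocentre of the aldehyde. The fallback builds the same centre by crotylboration and makes the alkyne afterwards. From 7, Brown (E)-crotylboration (the (E)-crotyl-B(Ipc)2 enantiomer expected to give the (S)-methyl centre, that from (−)-Ipc2BOMe; −78 °C, then NaOH/H2O2) should give (2S,3S,4S)-2-ethyl-4-methyl-1-[(triethylsilyl)oxy]hex-5-en-3-ol F5. TBSOTf/2,6-lutidine gives its TBS ether (2S,3S,4S)-3-[(tert-butyldimethylsilyl)oxy]-2-ethyl-4-methyl-1-[(triethylsilyl)oxy]hex-5-ene F6. Ozonolysis (O3, then PPh3) gives (2R,3R,4S)-3-[(tert-butyldimethylsilyl)oxy]-4-ethyl-2-methyl-5-[(triethylsilyl)oxy]pentanal F7. Corey–Fuchs olefination (CBr4, PPh3, 2,6-lutidine) gives (2S,3S,4S)-6,6-dibromo-3-[(tert-butyldimethylsilyl)oxy]-2-ethyl-4-methyl-1-[(triethylsilyl)oxy]hex-5-ene F8. n-BuLi followed by MeI converts F8 into 13, where the route is rejoined.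

**Further compounds**
F1 | step 18 | ethyl (2E,4S,5S,6S,7E,9E,11E,13E)-5-[(tert-butyldimethylsilyl)oxy]-2,4,10,12-tetraethyl-6,8-dimethyl-14-phenyltetradeca-2,7,9,11,13-pentaenoate | CCOC(=O)/C(CC)=C/[C@H](CC)[C@@H](O[Si](C)(C)C(C)(C)C)[C@@H](C)/C=C(C)/C=C(CC)/C=C(CC)/C=C/c1ccccc1
F2 | step 18 | (2E,4S,5S,6S,7E,9E,11E,13E)-5-[(tert-butyldimethylsilyl)oxy]-2,4,10,12-tetraethyl-6,8-dimethyl-14-phenyltetradeca-2,7,9,11,13-pentaen-1-ol | OC/C(CC)=C/[C@H](CC)[C@@H](O[Si](C)(C)C(C)(C)C)[C@@H](C)/C=C(C)/C=C(CC)/C=C(CC)/C=C/c1ccccc1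
F3 | step 14 | 2-[(1E,3E,5E)-2,4-diethyl-6-phenylhexa-1,3,5-trien-1-yl]-4,4,5,5-tetramethyl-1,3,2-dioxaborolane | CC1(C)OB(/C=C(CC)/C=C(CC)/C=C/c2ccccc2)OC1(C)C
F4 | step 14 | (2S,3S,4S,5E)-3-[(tert-butyldimethylsilyl)oxy]-2-ethyl-6-iodo-4-methyl-1-[(triethylsilyl)oxy]hept-5-ene | CC[Si](CC)(CC)OC[C@H](CC)[C@@H](O[Si](C)(C)C(C)(C)C)[C@@H](C)/C=C(C)/I
F5 | step 8 | (2S,3S,4S)-2-ethyl-4-methyl-1-[(triethylsilyl)oxy]hex-5-en-3-ol | CC[Si](CC)(CC)OC[C@H](CC)[C@@H](O)[C@@H](C)C=C
F6 | step 8 | (2S,3S,4S)-3-[(tert-butyldimethylsilyl)oxy]-2-ethyl-4-methyl-1-[(triethylsilyl)oxy]hex-5-ene | CC[Si](CC)(CC)OC[C@H](CC)[C@@H](O[Si](C)(C)C(C)(C)C)[C@@H](C)C=C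
F7 | step 8 | (2R,3R,4S)-3-[(tert-butyldimethylsilyl)oxy]-4-ethyl-2-methyl-5-[(triethylsilyl)oxy]pentanal | CC[Si](CC)(CC)OC[C@H](CC)[C@@H](O[Si](C)(C)C(C)(C)C)[C@@H](C)C=O
F8 | step 8 | (2S,3S,4S)-6,6-dibromo-3-[(tert-butyldimethylsilyl)oxy]-2-ethyl-4-methyl-1-[(triethylsilyl)oxy]hex-5-ene | CC[Si](CC)(CC)OC[C@H](CC)[C@@H](O[Si](C)(C)C(C)(C)C)[C@@H](C)C=C(Br)Br
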